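**Strategy.** The decalin (drimane numbering) is disconnected at C5–C6 and C10–C1. The key step exploits that C6 is a vinylic CH of the ring-B diene bonded to the ring-fusion carbon C5, which neighbours the quaternary C10 shared by rings A and B. A C6 vinyl radical, generated from acyclic iodo-trienone 11, attacks C5 of a C5=C10 alkene (6-endo, ring B). The tertiary C10 radical then closes ring A by Giese addition to a vinyl ketone. One operation forms both rings and the trans C5/C10 pair, steered by erasable C8/C9 stereocentres. A C9 dienyl triflate is finally joined to the oxepane half by B-alkyl Suzuki coupling.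

Key step: step 8

Remark: decalin atoms carry drimane numbers (C1–C10; methyls on C4, C4, C8, C10) and the oxepane half is named as a 1-benzoxepine. Compounds 1, 5 and 16, the Shi ketone and the reagents named under the conditions are taken as commercial.

**Left half (decalin dienyl triflate)**

Step 1
Reactants: 1 methyl 3-hydroxy-2,2-dimethylpropanoate
Product: 2 3-hydroxy-N-methoxy-N,2,2-trimethylpropanamide
Conditions: MeNH(OMe)·HCl, iPrMgCl (4 equiv), THF, −15 °C to rt
Reagents that add atoms: N,O-dimethylhydroxylamine hydrochloride, CNOC.Cl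
Why: Weinreb amidation of the ester by the chloromagnesium amide, which tolerates the free hydroxyl as its alkoxide; no stereocentre is involved.

Step 2
Reactants: 2 3-hydroxy-N-methoxy-N,2,2-trimethylpropanamide
Product: 3 N-methoxy-N,2,2-trimethyl-3-oxopropanamide
Conditions: Dess–Martin periodinane, NaHCO3, CH2Cl2, rt
Reagents that add atoms: none
Why: Dess–Martin oxidation of the neopentyl primary alcohol gives a non-enolisable aldehyde that cannot epimerise or self-condense.

Step 3
Reactants: 3 N-methoxy-N,2,2-trimethyl-3-oxopropanamide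
Product: 4 (E)-N-methoxy-N,2,2,4-tetramethyl-5-oxopent-3-enamide
Conditions: Ph3P=C(CH3)CHO, toluene, 100 °C
Reagents that add atoms: 2-(triphenylphosphoranylidene)propanal, CC(C=O)=P(c1ccccc1)(c1ccccc1)c1ccccc1
Why: Wittig olefination with the stabilised formyl ylide gives the thermodynamically favoured E enal, which becomes the E C5=C10 alkene needed for the trans ring fusion.

Step 4
Reactants: 5 (R)-but-3-yn-2-ol
Product: 6 (R)-but-3-yn-2-yl methanesulfonate
Conditions: MsCl, Et3N, CH2Cl2, 0 °C
Reagents that add atoms: methanesulfonyl chloride, CS(=O)(=O)Cl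
Why: O-sulfonylation of the propargylic alcohol proceeds with retention because the C–O bond is not broken.

Step 5
Reactants: 4 (E)-N-methoxy-N,2,2,4-tetramethyl-5-oxopent-3-enamide; 6 (R)-but-3-yn-2-yl methanesulfonate
Product: 8 (3E,5S,6S)-5-hydroxy-N-methoxy-N,2,2,4,6-pentamethyloct-3-en-7-ynamide, via allenylzinc 7 (not isolated)
Conditions: Pd(OAc)2 (5 mol %), PPh3, Et2Zn, THF, −20 °C
Reagents that add atoms: none
Why: Marshall–Tamaru propargylation: zerovalent palladium opens mesylate 6 by anti SN2′ attack, transmetalation gives allenylzinc 7, and its cyclic SE2′ addition to the aldehyde of 4 (Weinreb amide untouched) gives the anti homopropargylic alcohol, the methyl-bearing carbon (6S) arising from (R)-6 with net inversion and the carbinol (5S) from the transition state that keeps the aldehyde substituent anti to the allenyl methyl.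

Step 6
Reactants: 8 (3E,5S,6S)-5-hydroxy-N-methoxy-N,2,2,4,6-pentamethyloct-3-en-7-ynamide
Product: 10 (3E,5S,6S,7E)-5-hydroxy-8-iodo-N-methoxy-N,2,2,4,6-pentamethylocta-3,7-dienamide, via vinylstannane 9 (not isolated)
Conditions: Bu3SnH, PdCl2(PPh3)2 (cat.), THF, 0 °C; then I2, CH2Cl2, 0 °C
Reagents that add atoms: iodine, II
Why: Palladium-catalysed syn hydrostannation places tin on the terminal alkyne carbon (E), and iododestannylation with retention gives the vinyl iodide; the stereocentres are untouched.

Step 7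
Reactants: 10 (3E,5S,6S,7E)-5-hydroxy-8-iodo-N-methoxy-N,2,2,4,6-pentamethylocta-3,7-dienamide
Product: 11 (5E,7S,8S,9E)-7-hydroxy-10-iodo-4,4,6,8-tetramethyldeca-1,5,9-trien-3-one
Conditions: CH2=CHMgBr (3 equiv), THF, −10 °C; inverse quench into cold aq. HCl
Reagents that add atoms: vinylmagnesium bromide, C=C[Mg]Br
Why: Weinreb ketone synthesis: the chelated tetrahedral intermediate stops at the ketone, the first equivalent of Grignard reagent only deprotonates the hydroxyl, and the vinyl iodide is inert at this temperature.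

Step 8
Reactants: 11 (5E,7S,8S,9E)-7-hydroxy-10-iodo-4,4,6,8-tetramethyldeca-1,5,9-trien-3-one
Product: 12 (5S,8S,9S,10R)-9-hydroxy-4,4,8,10-tetramethyl-trans-decal-6-en-3-one
Conditions: Bu3SnH (1.3 equiv, syringe pump), AIBN, benzene, 80 °C, high dilution
Reagents that add atoms: none
Why: Bu3Sn• abstracts iodine from 11 to give the C6 vinyl radical, which closes ring B by 6-endo attack on C5 of the C5=C10 alkene (directly, or by 5-exo closure and cyclopropylcarbinyl ring expansion), and the resulting tertiary C10 radical closes ring A by 6-endo Giese addition to the vinyl ketone (C10–C1) before the α-keto radical takes hydrogen from the stannane. The closest known reaction types are vinyl-radical cyclisations onto trisubstituted alkenes and polyene radical cascades that end on an enone. Ring B closes in the 6-endo-trig mode because the proximal alkene carbon C10 is fully substituted, and ring A closes 6-endo-trig because the nucleophilic tertiary radical adds to the unsubstituted β-carbon of the enone. C5 is fixed by the erasable C8/C9 pair: in the chair-like transition state the C8 methyl is equatorial and the C9 hydroxyl axial, which avoids A(1,2) strain with the C10 methyl, so C6 adds to the face that leaves H5 syn to the hydroxyl (5S). C10 follows from chair-like closure of ring A with the bulky C4 chain equatorial on ring B, which makes the new C10–C1 bond equatorial and the methyl axial, anti to H5 (trans-decalin, 10R). The step needs both cyclisations to outrun hydrogen transfer, which slow stannane addition at high dilution secures, and 6-endo regiochemistry in both closures, which the substitution pattern and polarity matching secure.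

Step 9
Reactants: 12 (5S,8S,9S,10R)-9-hydroxy-4,4,8,10-tetramethyl-trans-decal-6-en-3-one
Product: 13 (5R,8S,10R)-4,4,8,10-tetramethyl-trans-decal-6-ene-3,9-dione
Conditions: Dess–Martin periodinane, NaHCO3, CH2Cl2, rt
Reagents that add atoms: none
Why: Dess–Martin oxidation of the hindered secondary C9 carbinol under buffered conditions spares the alkene and the C3 ketone; C8 becomes epimerisable but is erased in step 10 (the C5 descriptor changes by priority only).

Step 10
Reactants: 13 (5R,8S,10R)-4,4,8,10-tetramethyl-trans-decal-6-ene-3,9-dione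
Product: 14 (5S,10R)-4,4,8,10-tetramethyl-3-oxo-trans-decala-6,8-dien-9-yl trifluoromethanesulfonate
Conditions: KN(SiMe3)2 (0.98 equiv), THF, −78 to −40 °C; then PhNTf2, −78 to 0 °C
Reagents that add atoms: N-phenylbis(trifluoromethanesulfonimide), O=S(=O)(N(c1ccccc1)S(=O)(=O)C(F)(F)F)C(F)(F)F
Why: Regioselective enol triflate formation: H8 is both α to the C9 ketone and allylic to C6=C7, so equilibrating deprotonation with a slight deficit of base gives the conjugated C9 dienolate rather than the C2 enolate, and O-triflation fixes the C6=C7–C8=C9 diene.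

Step 11
Reactants: 14 (5S,10R)-4,4,8,10-tetramethyl-3-oxo-trans-decala-6,8-dien-9-yl trifluoromethanesulfonate
Product: 15 (3R,5R,10R)-3-hydroxy-4,4,8,10-tetramethyl-trans-decala-6,8-dien-9-yl trifluoromethanesulfonate
Conditions: NaBH4, MeOH/THF, −20 °C
Reagents that add atoms: none
Why: Borohydride reduction of the 4,4-dimethyl-3-ketone by axial hydride delivery from the face anti to the axial C4 and C10 methyls gives the equatorial 3R alcohol, and the dienyl triflate is inert (C5 geometry unchanged, descriptor changes by priority).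

**Right half (oxepane vinyl ketone)**

Step 12
Reactants: 16 (2E,6E)-farnesyl acetate
Product: 17 (2E,6R,7R,10R)-6,7:10,11-diepoxy-3,7,11-trimethyldodec-2-en-1-yl acetate
Conditions: D-fructose-derived Shi ketone (30 mol %), KHSO5 (Oxone), K2CO3, Bu4NHSO4, MeCN/dimethoxymethane/aq. buffer, 0 °C
Reagents that add atoms: potassium peroxymonosulfate, OOS(=O)(=O)[O-].[K+]
Why: Shi epoxidation: the chiral dioxirane epoxidises the two electron-rich trisubstituted alkenes through a spiro transition state to give the R,R-configured epoxides, while the 2,3-alkene is deactivated by the allylic acetate.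

Step 13
Reactants: 17 (2E,6R,7R,10R)-6,7:10,11-diepoxy-3,7,11-trimethyldodec-2-en-1-yl acetate
Product: 18 [(3R,5aR,6S,9aR)-3-hydroxy-2,2,5a-trimethyl-7-methylidenedecahydro-1-benzoxepin-6-yl]methyl acetate
Conditions: TMSOTf (1.2 equiv), 2,6-di-tert-butyl-4-methylpyridine, CH2Cl2, −78 °C; then 1 M HCl, THF
Reagents that add atoms: none
Why: Tandem oxa- and carbacyclisation of a polyepoxide: silyl activation of the terminal epoxide, endo attack of the neighbouring epoxide oxygen at the tertiary carbon (oxepane), anti opening of the resulting epoxonium at its tertiary carbon by the 2,3-alkene through a chair and loss of a methyl proton set the trans ring fusion (inversion at C5a) and the equatorial CH2OAc cis to the angular methyl.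

Step 14
Reactants: 18 [(3R,5aR,6S,9aR)-3-hydroxy-2,2,5a-trimethyl-7-methylidenedecahydro-1-benzoxepin-6-yl]methyl acetate
Product: 19 [(3R,5aR,6S,7S,9aR)-3-hydroxy-2,2,5a,7-tetramethyldecahydro-1-benzoxepin-6-yl]methyl acetate
Conditions: H2 (1 atm), PtO2, EtOAc, rt
Reagents that add atoms: none
Why: Heterogeneous hydrogenation delivers hydrogen to the exocyclic alkene from the face opposite the axial angular methyl, which leaves the new C7 methyl cis to the angular methyl and to the C6 side chain (7S).

Step 15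
Reactants: 19 [(3R,5aR,6S,7S,9aR)-3-hydroxy-2,2,5a,7-tetramethyldecahydro-1-benzoxepin-6-yl]methyl acetate
Product: 20 (3R,5aR,6S,7S,9aR)-6-(hydroxymethyl)-2,2,5a,7-tetramethyldecahydro-1-benzoxepin-3-ol
Conditions: K2CO3 (cat.), MeOH, rt
Reagents that add atoms: none
Why: Base-catalysed methanolysis (transesterification) of the primary acetate touches no stereocentre.

Step 16
Reactants: 20 (3R,5aR,6S,7S,9aR)-6-(hydroxymethyl)-2,2,5a,7-tetramethyldecahydro-1-benzoxepin-3-ol
Product: 21 (5aR,6S,7S,9aR)-2,2,5a,7-tetramethyl-3-oxodecahydro-1-benzoxepine-6-carbaldehyde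
Conditions: Dess–Martin periodinane (2.5 equiv), NaHCO3, CH2Cl2, rt
Reagents that add atoms: none
Why: Double Dess–Martin oxidation converts the primary alcohol to the aldehyde and the oxepanol to the ketone, and the aldehyde α-carbon keeps its equatorial, thermodynamically preferred configuration.

Step 17
Reactants: 21 (5aR,6S,7S,9aR)-2,2,5a,7-tetramethyl-3-oxodecahydro-1-benzoxepine-6-carbaldehyde
Product: 22 (5aR,6S,7S,9aR)-6-ethenyl-2,2,5a,7-tetramethyloctahydro-1-benzoxepin-3(2H)-one
Conditions: Ph3PCH3Br (1.1 equiv), KN(SiMe3)2, THF, 0 °C; then 21, −78 to 0 °C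
Reagents that add atoms: methyltriphenylphosphonium bromide, C[P+](c1ccccc1)(c1ccccc1)c1ccccc1.[Br-]
Why: Wittig methylenation is chemoselective for the aldehyde over the α-quaternary ketone at low temperature with one equivalent of ylide.

**Fragment union**

Step 18
Reactants: 22 (5aR,6S,7S,9aR)-6-ethenyl-2,2,5a,7-tetramethyloctahydro-1-benzoxepin-3(2H)-one; 15 (3R,5R,10R)-3-hydroxy-4,4,8,10-tetramethyl-trans-decala-6,8-dien-9-yl trifluoromethanesulfonate
Product: 24 CNP0106412.2, via alkylborane 23 (not isolated)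
Conditions: 22, 9-BBN, THF, rt; then 15, PdCl2(dppf), Ph3As, Cs2CO3, DMF/H2O, rt to 45 °C
Reagents that add atoms: none
Why: B-alkyl Suzuki–Miyaura coupling: 9-BBN hydroborates the terminal vinyl group anti-Markovnikov faster than it reduces the hindered ketone, and alkylborane 23 couples at C9 of the dienyl triflate (a 2,6,6-trisubstituted cyclohexenyl triflate type) with retention of all stereocentres.

**Compound list**

1 | methyl 3-hydroxy-2,2-dimethylpropanoate | COC(=O)C(C)(C)CO | starting material
2 | 3-hydroxy-N-methoxy-N,2,2-trimethylpropanamide | CON(C)C(=O)C(C)(C)CO | intermediate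
3 | N-methoxy-N,2,2-trimethyl-3-oxopropanamide | CON(C)C(=O)C(C)(C)C=O | intermediate
4 | (E)-N-methoxy-N,2,2,4-tetramethyl-5-oxopent-3-enamide | CON(C)C(=O)C(C)(C)/C=C(\C)C=O | intermediate
5 | (R)-but-3-yn-2-ol | C#C[C@@H](C)O | starting material
6 | (R)-but-3-yn-2-yl methanesulfonate | C#C[C@@H](C)OS(C)(=O)=O | intermediate
7 | (P)-buta-1,2-dien-1-yl(ethyl)zinc | CC[Zn]C([H])=[C@@]=C([H])C | intermediate
8 | (3E,5S,6S)-5-hydroxy-N-methoxy-N,2,2,4,6-pentamethyloct-3-en-7-ynamide (anti) | C#C[C@H](C)[C@H](O)/C(C)=C/C(C)(C)C(=O)N(C)OC | intermediate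
9 | (3E,5S,6S,7E)-5-hydroxy-N-methoxy-N,2,2,4,6-pentamethyl-8-(tributylstannyl)octa-3,7-dienamide | CCCC[Sn](CCCC)(CCCC)/C=C/[C@H](C)[C@H](O)/C(C)=C/C(C)(C)C(=O)N(C)OC | intermediate
10 | (3E,5S,6S,7E)-5-hydroxy-8-iodo-N-methoxy-N,2,2,4,6-pentamethylocta-3,7-dienamide | I/C=C/[C@H](C)[C@H](O)/C(C)=C/C(C)(C)C(=O)N(C)OC | intermediate
11 | (5E,7S,8S,9E)-7-hydroxy-10-iodo-4,4,6,8-tetramethyldeca-1,5,9-trien-3-one | I/C=C/[C@H](C)[C@H](O)/C(C)=C/C(C)(C)C(=O)C=C | intermediate
12 | (5S,8S,9S,10R)-9-hydroxy-4,4,8,10-tetramethyl-trans-decal-6-en-3-one (9-OH, 8-Me and H5 on the face opposite the 10-Me) | C[C@@H]1[C@H](O)[C@]2(C)CCC(=O)C(C)(C)[C@H]2C=C1 | intermediate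
13 | (5R,8S,10R)-4,4,8,10-tetramethyl-trans-decal-6-ene-3,9-dione | C[C@@H]1C(=O)[C@]2(C)CCC(=O)C(C)(C)[C@H]2C=C1 | intermediate
14 | (5S,10R)-4,4,8,10-tetramethyl-3-oxo-trans-decala-6,8-dien-9-yl trifluoromethanesulfonate | CC1=C(OS(=O)(=O)C(F)(F)F)[C@]2(C)CCC(=O)C(C)(C)[C@H]2C=C1 | intermediate
15 | (3R,5R,10R)-3-hydroxy-4,4,8,10-tetramethyl-trans-decala-6,8-dien-9-yl trifluoromethanesulfonate (3-OH equatorial, cis to the 10-Me) | CC1=C(OS(=O)(=O)C(F)(F)F)[C@]2(C)CC[C@@H](O)C(C)(C)[C@H]2C=C1 | intermediate
16 | (2E,6E)-farnesyl acetate | CC(C)=CCC/C(C)=C/CC/C(C)=C/COC(C)=O | starting material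
17 | (2E,6R,7R,10R)-6,7:10,11-diepoxy-3,7,11-trimethyldodec-2-en-1-yl acetate | CC1(C)O[C@@H]1CC[C@@]1(C)O[C@@H]1CC/C(C)=C/COC(C)=O | intermediate
18 | [(3R,5aR,6S,9aR)-3-hydroxy-2,2,5a-trimethyl-7-methylidenedecahydro-1-benzoxepin-6-yl]methyl acetate (trans-fused) | CC(=O)OC[C@H]1C(=C)CC[C@H]2OC(C)(C)[C@H](O)CC[C@@]21C | intermediate
19 | [(3R,5aR,6S,7S,9aR)-3-hydroxy-2,2,5a,7-tetramethyldecahydro-1-benzoxepin-6-yl]methyl acetate | CC(=O)OC[C@H]1[C@@H](C)CC[C@H]2OC(C)(C)[C@H](O)CC[C@@]21C | intermediate
20 | (3R,5aR,6S,7S,9aR)-6-(hydroxymethyl)-2,2,5a,7-tetramethyldecahydro-1-benzoxepin-3-ol | OC[C@H]1[C@@H](C)CC[C@H]2OC(C)(C)[C@H](O)CC[C@@]21C | intermediate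
21 | (5aR,6S,7S,9aR)-2,2,5a,7-tetramethyl-3-oxodecahydro-1-benzoxepine-6-carbaldehyde | O=C[C@H]1[C@@H](C)CC[C@H]2OC(C)(C)C(=O)CC[C@@]21C | intermediate
22 | (5aR,6S,7S,9aR)-6-ethenyl-2,2,5a,7-tetramethyloctahydro-1-benzoxepin-3(2H)-one | C=C[C@H]1[C@@H](C)CC[C@H]2OC(C)(C)C(=O)CC[C@@]21C | intermediate
23 | B-{2-[(5aR,6S,7S,9aR)-2,2,5a,7-tetramethyl-3-oxodecahydro-1-benzoxepin-6-yl]ethyl}-9-borabicyclo[3.3.1]nonane | C1CC2CCCC(C1)B2CC[C@H]1[C@@H](C)CC[C@H]2OC(C)(C)C(=O)CC[C@@]21C | intermediate
24 | CNP0106412.2: (5aR,6S,7S,9aR)-6-{2-[(3R,5S,10R)-3-hydroxy-4,4,8,10-tetramethyl-trans-decala-6,8-dien-9-yl]ethyl}-2,2,5a,7-tetramethyloctahydro-1-benzoxepin-3(2H)-one | CC1=C(CC[C@H]2[C@@H](C)CC[C@H]3OC(C)(C)C(=O)CC[C@@]32C)[C@]2(C)CC[C@@H](O)C(C)(C)[C@H]2C=C1 | target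

**Count.** Total steps: 18. Longest linear sequence: 11 steps (steps 1, 2, 3, 5, 6, 7, 8, 9, 10, 11, 18).

**Steps most likely to fail**

Step 8. The cascade may break down through hydrogen transfer to the vinyl or the tertiary radical before the second ring closes, or through poor facial selectivity in the first closure. The fallback sets out from 10 and comes back at 12, and it still closes ring B at C5–C6. Amide 10 is cyclised with Bu3SnH/AIBN in the presence of phenyl vinyl sulfone, so that the C10 radical is trapped intermolecularly anti to the C5 side chain, which should give monocyclic sulfone F1. Treatment of F1 with LiN(iPr)2 lets the α-sulfonyl carbanion acylate the Weinreb amide and close ring A at C2–C3, giving β-keto sulfone F2. Reductive desulfonylation of F2 with SmI2 in THF/MeOH returns 12.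

Step 10. Enolisation may scramble between C8 (C9 ketone) and C2 (C3 ketone), giving mixed enol triflates. The fallback sets out from 13 and comes back at 15. NaBH4 at −78 °C should reduce the less hindered C3 ketone first to give hydroxy ketone F3. Silylation with Et3SiOTf/2,6-lutidine gives silyl ether F4, in which only the C9 ketone can enolise. KN(SiMe3)2/PhNTf2 then gives silyl-protected triflate F5, and HF·pyridine returns 15.

Step 18. Transmetalation and reductive elimination at the tetrasubstituted triflate next to the quaternary C10 may be slow, so that protodeboronation or β-hydride elimination of the alkyl group takes over. The fallback sets out from 22 and comes back at 24 by a Negishi coupling. Hydroboration–oxidation of 22 (9-BBN; then NaBO3) gives primary alcohol F6. I2/PPh3/imidazole converts F6 into primary iodide F7. Zinc insertion (Zn dust, LiCl, THF) gives alkylzinc iodide F8, which is coupled in excess with 15 using Pd(OAc)2 and SPhos in THF to give 24.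

Further compounds
F1 | step 8 | 3-[(1S,4S,5S,6R)-5-hydroxy-4,6-dimethyl-6-(2-phenylsulfonylethyl)cyclohex-2-en-1-yl]... Weinreb amide: N-methoxy-N,2-dimethyl-2-[ring]propanamide, sulfonylethyl group trans to the C5 side chain | C[C@@H]1[C@H](O)[C@](C)(CCS(=O)(=O)c2ccccc2)[C@@H](C(C)(C)C(=O)N(C)OC)C=C1
F2 | step 8 | 2-(phenylsulfonyl) derivative of 12 (C2 epimers) | C[C@@H]1[C@H](O)[C@]2(C)CC(S(=O)(=O)c3ccccc3)C(=O)C(C)(C)[C@H]2C=C1
F3 | step 10 | (3R,8S,10R)-3-hydroxy-4,4,8,10-tetramethyl-trans-decal-6-en-9-one | C[C@@H]1C(=O)[C@]2(C)CC[C@@H](O)C(C)(C)[C@H]2C=C1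
F4 | step 10 | 3-O-triethylsilyl ether of F3 | C[C@@H]1C(=O)[C@]2(C)CC[C@@H](O[Si](CC)(CC)CC)C(C)(C)[C@H]2C=C1
F5 | step 10 | 3-O-triethylsilyl ether of 15 | CC1=C(OS(=O)(=O)C(F)(F)F)[C@]2(C)CC[C@@H](O[Si](CC)(CC)CC)C(C)(C)[C@H]2C=C1
F6 | step 18 | (5aR,6S,7S,9aR)-6-(2-hydroxyethyl)-2,2,5a,7-tetramethyloctahydro-1-benzoxepin-3(2H)-one | OCC[C@H]1[C@@H](C)CC[C@H]2OC(C)(C)C(=O)CC[C@@]21C
F7 | step 18 | (5aR,6S,7S,9aR)-6-(2-iodoethyl)-2,2,5a,7-tetramethyloctahydro-1-benzoxepin-3(2H)-one | ICC[C@H]1[C@@H](C)CC[C@H]2OC(C)(C)C(=O)CC[C@@]21C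
F8 | step 18 | {2-[(5aR,6S,7S,9aR)-2,2,5a,7-tetramethyl-3-oxodecahydro-1-benzoxepin-6-yl]ethyl}zinc iodide | I[Zn]CC[C@H]1[C@@H](C)CC[C@H]2OC(C)(C)C(=O)CC[C@@]21C
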